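**Plan**

- Retrosynthesis cuts first the S–O bonds of a 5‑tosylate and a 7‑triflate (free 5‑ and 7‑hydroxyls), then O1–C2 of ring C (cyclodehydration of a 2‑hydroxyaryl 1,3‑diketone), then C8a–O1 and C4a–C4 together (aryne plus carboxylate).
- Enabling feature: in ring A the neighbouring carbons C8a and C4a carry O1 and C4, and the C5 oxygen beside C4a, worn as a sulfonate, polarises an aryne spanning C4a–C8a so that oxygen enters at C8a.
- Forward: ring A is made as 2‑silylaryl triflate 13 from methyl 3,5‑dihydroxy‑4‑methoxybenzoate (steps 1–8); C2, C3, the 3‑O‑prenyl group and ring B are assembled as caesium β‑ketocarboxylate 22 by aldol addition and oxidation (steps 9–13).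
- Step 14 inserts the aryne into the carboxylate C–O bond without closing a ring; ring C closes under mild acid (step 15) and hydroxide removes both sulfonates (step 16).
- Stereochemistry: the target is achiral; the stereocentres of 20, 21, 22 and 25 are racemic and vanish on oxidation and on aromatisation of ring C.

Key step: step 14

Assumption: methyl 3,5‑dihydroxy‑4‑methoxybenzoate is taken as a catalogue compound, and the 7‑oxygen is carried as a triflate instead of a tosylate so that the two phenols freed in step 7 are sulfonylated together; an aryl triflate with no silyl neighbour is taken to be inert to CsF.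

Abbreviations: prenyl = 3‑methylbut‑2‑en‑1‑yl; tosyl (Ts) = 4‑methylbenzenesulfonyl; triflyl (Tf) = trifluoromethanesulfonyl.

**Route**

Step 1
Reactants: 1 methyl 3,5‑dihydroxy‑4‑methoxybenzoate
Product: 2 methyl 3,5‑bis(benzyloxy)‑4‑methoxybenzoate
Conditions: BnBr (2.3 equiv), K2CO3, DMF, 60 °C
Reagents that add atoms: benzyl bromide, BrCc1ccccc1
Why: Williamson ether synthesis on the two equivalent phenols; benzyl ethers survive LiAlH4, peracid and n‑BuLi and leave by hydrogenolysis once the tosylate and the C–Si bond are in place.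

Step 2
Reactants: 2 methyl 3,5‑bis(benzyloxy)‑4‑methoxybenzoate
Product: 3 [3,5‑bis(benzyloxy)‑4‑methoxyphenyl]methanol
Conditions: LiAlH4, THF, 0 °C
Reagents that add atoms: none
Why: LiAlH4 reduction of the methyl ester to the benzylic alcohol, the ethers being inert to hydride.

Step 3
Reactants: 3 [3,5‑bis(benzyloxy)‑4‑methoxyphenyl]methanol
Product: 4 3,5‑bis(benzyloxy)‑4‑methoxybenzaldehyde
Conditions: MnO2 (activated, excess), CH2Cl2, rt
Reagents that add atoms: none
Why: MnO2 oxidation is selective for benzylic alcohols and stops at the aldehyde.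

Step 4
Reactants: 4 3,5‑bis(benzyloxy)‑4‑methoxybenzaldehyde
Product: 6 3,5‑bis(benzyloxy)‑4‑methoxyphenol, via aryl formate 5 (not isolated)
Conditions: mCPBA, CH2Cl2, rt; then K2CO3 (cat.), MeOH, rt
Reagents that add atoms: 3‑chloroperoxybenzoic acid, OOC(=O)c1cccc(Cl)c1
Why: Dakin‑type Baeyer–Villiger oxidation in which the para‑methoxy group makes the electron‑rich aryl ring migrate in preference to hydride, followed by methanolysis of the formate.

Step 5
Reactants: 6 3,5‑bis(benzyloxy)‑4‑methoxyphenol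
Product: 7 3,5‑bis(benzyloxy)‑2‑bromo‑4‑methoxyphenol
Conditions: NBS (1.0 equiv), CH2Cl2, −78 → −20 °C
Reagents that add atoms: N‑bromosuccinimide, O=C1CCC(=O)N1Br
Why: electrophilic aromatic bromination ortho to the free phenol; the two open ring positions are equivalent by symmetry and the para position is blocked by methoxy, so one equivalent of NBS at low temperature should give a single monobromide.

Step 6
Reactants: 7 3,5‑bis(benzyloxy)‑2‑bromo‑4‑methoxyphenol
Product: 11 3,5‑bis(benzyloxy)‑4‑methoxy‑2‑(trimethylsilyl)phenyl 4‑methylbenzenesulfonate, via silyl ether 8 (not isolated), via aryllithium 9 (not isolated), via lithium phenoxide 10 (not isolated)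
Conditions: (Me3Si)2NH, THF, 65 °C, then evaporate; n‑BuLi (1.1 equiv), THF, −78 °C; TsCl (1.3 equiv), −78 °C → rt
Reagents that add atoms: hexamethyldisilazane, C[Si](C)(C)N[Si](C)(C)C; 4‑toluenesulfonyl chloride, Cc1ccc(cc1)S(Cl)(=O)=O
Why: bromine–lithium exchange followed by retro‑Brook 1,3‑O→C silyl migration, for which only the silyloxy neighbour (the later 5‑oxygen) can be the donor because the other neighbour is a benzyl ether, then O‑sulfonylation of the released lithium phenoxide, so that silicon ends at the later C4a and the tosylate at the later C5 oxygen with no sulfonate present during the organolithium stage.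

Step 7
Reactants: 11 3,5‑bis(benzyloxy)‑4‑methoxy‑2‑(trimethylsilyl)phenyl 4‑methylbenzenesulfonate
Product: 12 3,5‑dihydroxy‑4‑methoxy‑2‑(trimethylsilyl)phenyl 4‑methylbenzenesulfonate
Conditions: H2 (1 atm), Pd/C (10% palladium on carbon), EtOAc, rt
Reagents that add atoms: none
Why: Pd‑catalysed hydrogenolysis of the benzyl ethers under neutral conditions, to which the aryl tosylate and the aryl–silicon bond are inert.

Step 8
Reactants: 12 3,5‑dihydroxy‑4‑methoxy‑2‑(trimethylsilyl)phenyl 4‑methylbenzenesulfonate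
Product: 13 2‑methoxy‑5‑(tosyloxy)‑4‑(trimethylsilyl)‑1,3‑phenylene bis(trifluoromethanesulfonate)
Conditions: Tf2O (2.4 equiv), pyridine, CH2Cl2, −78 → 0 °C
Reagents that add atoms: trifluoromethanesulfonic anhydride, O=S(=O)(OS(=O)(=O)C(F)(F)F)C(F)(F)F
Why: O‑triflation of both phenols with Tf2O and pyridine, the usual last step of 2‑silylaryl triflate syntheses; the triflate beside silicon becomes the aryne leaving group and the remote one is a base‑labile mask of the 7‑hydroxyl.

Step 9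
Reactants: 14 4‑hydroxybenzaldehyde; 15 prenyl bromide (1‑bromo‑3‑methylbut‑2‑ene)
Product: 16 4‑(prenyloxy)benzaldehyde
Conditions: K2CO3, acetone, reflux
Reagents that add atoms: none
Why: Williamson ether synthesis, SN2 attack of the phenoxide at the primary allylic bromide.

Step 10
Reactants: 17 methyl glycolate (methyl 2‑hydroxyacetate); 15 prenyl bromide
Product: 18 methyl 2‑(prenyloxy)acetate
Conditions: NaH (1.05 equiv), Bu4NI (cat.), THF, 0 °C → rt
Reagents that add atoms: none
Why: Williamson ether synthesis of the glycolate alkoxide with the reactive allylic bromide, run cold to suppress self‑transesterification of the glycolate.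

Step 11
Reactants: 18 methyl 2‑(prenyloxy)acetate; 16 4‑(prenyloxy)benzaldehyde
Product: 20 methyl 3‑hydroxy‑2‑(prenyloxy)‑3‑[4‑(prenyloxy)phenyl]propanoate (racemic diastereomer mixture), via lithium enolate 19 (not isolated)
Conditions: LiN(iPr)2, THF, −78 °C; then 16, −78 °C; aq. NH4Cl
Reagents that add atoms: none
Why: aldol addition of the lithium ester enolate at −78 °C, below the temperature at which allyloxy enolates undergo 2,3‑Wittig rearrangement; the two new stereocentres are left uncontrolled because one is oxidised in step 12 and the other becomes sp2 in step 15.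

Step 12
Reactants: 20 methyl 3‑hydroxy‑2‑(prenyloxy)‑3‑[4‑(prenyloxy)phenyl]propanoate
Product: 21 methyl 3‑oxo‑2‑(prenyloxy)‑3‑[4‑(prenyloxy)phenyl]propanoate (racemic)
Conditions: Dess–Martin periodinane, NaHCO3, CH2Cl2, 0 °C → rt
Reagents that add atoms: none
Why: Dess–Martin oxidation of the benzylic secondary alcohol to the aryl ketone under buffered neutral conditions that leave the trisubstituted alkenes alone.

Step 13
Reactants: 21 methyl 3‑oxo‑2‑(prenyloxy)‑3‑[4‑(prenyloxy)phenyl]propanoate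
Product: 22 caesium 3‑oxo‑2‑(prenyloxy)‑3‑[4‑(prenyloxy)phenyl]propanoate (racemic)
Conditions: CsOH·H2O (1.05 equiv), THF–H2O, 0 °C → rt; freeze‑dry; toluene azeotrope, vacuum
Reagents that add atoms: caesium hydroxide monohydrate, O.[Cs+].[OH-]
Why: ester saponification with one equivalent of CsOH, which gives the caesium β‑ketocarboxylate directly so that the free β‑keto acid, prone to decarboxylation, is never formed; the substrate sits mostly as its enolate, which shields the ketone from retro‑Claisen cleavage.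

Step 14
Reactants: 13 2‑methoxy‑5‑(tosyloxy)‑4‑(trimethylsilyl)‑1,3‑phenylene bis(trifluoromethanesulfonate); 22 caesium 3‑oxo‑2‑(prenyloxy)‑3‑[4‑(prenyloxy)phenyl]propanoate (1.5 equiv)
Product: 25 1‑[2‑hydroxy‑3‑methoxy‑6‑(tosyloxy)‑4‑(triflyloxy)phenyl]‑2‑(prenyloxy)‑3‑[4‑(prenyloxy)phenyl]propane‑1,3‑dione (racemic), via aryne 23 (not isolated), via arylcaesium ester 24 (not isolated)
Conditions: CsF (3 equiv), 18‑crown‑6 (3 equiv), 4 Å MS, THF, 25 → 50 °C; aq. NH4Cl
Reagents that add atoms: none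
Why: Fluoride removes the silyl group at C4a and triflate leaves from C8a (triflate is expelled far faster than the tosylate on the other side), giving aryne 23; the carboxylate oxygen of 22 adds to C8a and the aryl anion left at C4a attacks the new ester carbonyl through a four‑membered transition state, so the acyl group moves from oxygen to carbon and the C8a phenoxide is released, forming C8a–O1 and C4a–C4. The closest known reaction is the CsF‑mediated insertion of arynes from 2‑silylaryl triflates into the acyl C–O bond of carboxylic acids to give 2‑hydroxyaryl ketones. No ring is closed, and the only stereocentre (C3 of the chain) stays racemic and is removed in step 15. The step needs oxygen to attack C8a and not C4a: the 5‑tosyloxy group beside C4a is a stronger σ‑acceptor and bulkier than the 8‑methoxy group beside C8a, so attack should go to the distal carbon C8a with the negative charge developing next to the sulfonate. The preformed dry caesium salt in THF leaves no O–H or acidic solvent proton to quench the aryl anion, and holding the temperature at or below 50 °C protects the β‑ketocarboxylate from decarboxylation.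

Step 15
Reactants: 25 1‑[2‑hydroxy‑3‑methoxy‑6‑(tosyloxy)‑4‑(triflyloxy)phenyl]‑2‑(prenyloxy)‑3‑[4‑(prenyloxy)phenyl]propane‑1,3‑dione
Product: 26 8‑methoxy‑3‑(prenyloxy)‑2‑[4‑(prenyloxy)phenyl]‑5‑(tosyloxy)‑7‑(triflyloxy)‑4H‑chromen‑4‑one
Conditions: camphorsulfonic acid (0.2 equiv), 4 Å MS, CH2Cl2, rt → 40 °C
Reagents that add atoms: none
Why: acid‑catalysed cyclodehydration of a 2‑hydroxyaryl 1,3‑diketone (second stage of the Baker–Venkataraman flavone synthesis): the C8a hydroxyl adds to the aroyl carbonyl (6‑exo‑trig) and loss of water forms O1–C2 and the C2=C3 bond, the mild anhydrous acid sparing the prenyl ethers.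

Step 16
Reactants: 26 8‑methoxy‑3‑(prenyloxy)‑2‑[4‑(prenyloxy)phenyl]‑5‑(tosyloxy)‑7‑(triflyloxy)‑4H‑chromen‑4‑one
Product: 27 5,7‑dihydroxy‑8‑methoxy‑3‑(prenyloxy)‑2‑[4‑(prenyloxy)phenyl]‑4H‑chromen‑4‑one (5,7‑dihydroxy‑8‑methoxy‑3,4'‑diprenyloxyflavone)
Conditions: KOH (1 M aq., 6 equiv), 1,4‑dioxane, rt → 40 °C; then 1 M HCl to pH 5
Reagents that add atoms: none
Why: hydrolysis of aryl sulfonates by hydroxide attack at sulfur (S–O cleavage), fast here because the 5‑ and 7‑phenoxides are conjugated with the C4 carbonyl, while prenyl ethers are inert to base and the alcohol‑free medium generates no alkylating sulfonate ester.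

**Compound list**

1 | methyl 3,5‑dihydroxy‑4‑methoxybenzoate | COC(=O)c1cc(O)c(OC)c(O)c1 | starting material
2 | methyl 3,5‑bis(benzyloxy)‑4‑methoxybenzoate | COC(=O)c1cc(OCc2ccccc2)c(OC)c(OCc2ccccc2)c1 | intermediate
3 | [3,5‑bis(benzyloxy)‑4‑methoxyphenyl]methanol | OCc1cc(OCc2ccccc2)c(OC)c(OCc2ccccc2)c1 | intermediate
4 | 3,5‑bis(benzyloxy)‑4‑methoxybenzaldehyde | O=Cc1cc(OCc2ccccc2)c(OC)c(OCc2ccccc2)c1 | intermediate
5 | 3,5‑bis(benzyloxy)‑4‑methoxyphenyl formate | O=COc1cc(OCc2ccccc2)c(OC)c(OCc2ccccc2)c1 | intermediate (not isolated)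
6 | 3,5‑bis(benzyloxy)‑4‑methoxyphenol | Oc1cc(OCc2ccccc2)c(OC)c(OCc2ccccc2)c1 | intermediate
7 | 3,5‑bis(benzyloxy)‑2‑bromo‑4‑methoxyphenol | Oc1cc(OCc2ccccc2)c(OC)c(OCc2ccccc2)c1Br | intermediate
8 | [3,5‑bis(benzyloxy)‑2‑bromo‑4‑methoxyphenoxy]trimethylsilane | C[Si](C)(C)Oc1cc(OCc2ccccc2)c(OC)c(OCc2ccccc2)c1Br | intermediate (not isolated)
9 | {2,4‑bis(benzyloxy)‑3‑methoxy‑6‑[(trimethylsilyl)oxy]phenyl}lithium | C[Si](C)(C)Oc1cc(OCc2ccccc2)c(OC)c(OCc2ccccc2)c1[Li] | intermediate (not isolated)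
10 | lithium 3,5‑bis(benzyloxy)‑4‑methoxy‑2‑(trimethylsilyl)phenoxide | [Li+].[O-]c1cc(OCc2ccccc2)c(OC)c(OCc2ccccc2)c1[Si](C)(C)C | intermediate (not isolated)
11 | 3,5‑bis(benzyloxy)‑4‑methoxy‑2‑(trimethylsilyl)phenyl 4‑methylbenzenesulfonate | Cc1ccc(cc1)S(=O)(=O)Oc1cc(OCc2ccccc2)c(OC)c(OCc2ccccc2)c1[Si](C)(C)C | intermediate
12 | 3,5‑dihydroxy‑4‑methoxy‑2‑(trimethylsilyl)phenyl 4‑methylbenzenesulfonate | Cc1ccc(cc1)S(=O)(=O)Oc1cc(O)c(OC)c(O)c1[Si](C)(C)C | intermediate
13 | 2‑methoxy‑5‑(tosyloxy)‑4‑(trimethylsilyl)‑1,3‑phenylene bis(trifluoromethanesulfonate) | Cc1ccc(cc1)S(=O)(=O)Oc1cc(OS(=O)(=O)C(F)(F)F)c(OC)c(OS(=O)(=O)C(F)(F)F)c1[Si](C)(C)C | intermediate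
14 | 4‑hydroxybenzaldehyde | O=Cc1ccc(O)cc1 | starting material
15 | prenyl bromide (1‑bromo‑3‑methylbut‑2‑ene) | CC(C)=CCBr | starting material
16 | 4‑(prenyloxy)benzaldehyde | O=Cc1ccc(OCC=C(C)C)cc1 | intermediate
17 | methyl glycolate | COC(=O)CO | starting material
18 | methyl 2‑(prenyloxy)acetate | COC(=O)COCC=C(C)C | intermediate
19 | lithium enolate of methyl 2‑(prenyloxy)acetate | COC(O[Li])=COCC=C(C)C | intermediate (not isolated)
20 | methyl 3‑hydroxy‑2‑(prenyloxy)‑3‑[4‑(prenyloxy)phenyl]propanoate (racemic, both diastereomers) | COC(=O)C(OCC=C(C)C)C(O)c1ccc(OCC=C(C)C)cc1 | intermediate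
21 | methyl 3‑oxo‑2‑(prenyloxy)‑3‑[4‑(prenyloxy)phenyl]propanoate (racemic) | COC(=O)C(OCC=C(C)C)C(=O)c1ccc(OCC=C(C)C)cc1 | intermediate
22 | caesium 3‑oxo‑2‑(prenyloxy)‑3‑[4‑(prenyloxy)phenyl]propanoate (racemic) | [Cs+].[O-]C(=O)C(OCC=C(C)C)C(=O)c1ccc(OCC=C(C)C)cc1 | intermediate
23 | 3‑methoxy‑6‑(tosyloxy)‑4‑(triflyloxy)‑1,2‑didehydrobenzene (aryne across C4a–C8a) | COC1=C(OS(=O)(=O)C(F)(F)F)C=C(OS(=O)(=O)c2ccc(C)cc2)C#C1 | intermediate (not isolated)
24 | arylcaesium ester: 2‑caesio‑6‑methoxy‑3‑(tosyloxy)‑5‑(triflyloxy)phenyl 3‑oxo‑2‑(prenyloxy)‑3‑[4‑(prenyloxy)phenyl]propanoate | COc1c(OS(=O)(=O)C(F)(F)F)cc(OS(=O)(=O)c2ccc(C)cc2)c([Cs])c1OC(=O)C(OCC=C(C)C)C(=O)c1ccc(OCC=C(C)C)cc1 | intermediate (not isolated)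
25 | 1‑[2‑hydroxy‑3‑methoxy‑6‑(tosyloxy)‑4‑(triflyloxy)phenyl]‑2‑(prenyloxy)‑3‑[4‑(prenyloxy)phenyl]propane‑1,3‑dione (racemic) | COc1c(O)c(C(=O)C(OCC=C(C)C)C(=O)c2ccc(OCC=C(C)C)cc2)c(OS(=O)(=O)c2ccc(C)cc2)cc1OS(=O)(=O)C(F)(F)F | intermediate
26 | 8‑methoxy‑3‑(prenyloxy)‑2‑[4‑(prenyloxy)phenyl]‑5‑(tosyloxy)‑7‑(triflyloxy)‑4H‑chromen‑4‑one | COc1c(OS(=O)(=O)C(F)(F)F)cc(OS(=O)(=O)c2ccc(C)cc2)c2c(=O)c(OCC=C(C)C)c(-c3ccc(OCC=C(C)C)cc3)oc12 | intermediate
27 | 5,7‑dihydroxy‑8‑methoxy‑3,4'‑diprenyloxyflavone | COc1c(O)cc(O)c2c(=O)c(OCC=C(C)C)c(-c3ccc(OCC=C(C)C)cc3)oc12 | target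

**Count and risks**

Total steps: 16. Longest linear sequence: 11 (steps 1–8, 14, 15, 16).

Step 14. β‑Ketocarboxylates have not been put through this insertion, and several processes can divert it. The salt may decarboxylate before it meets the aryne. The acidic C3–H of the O‑aryl ester may transfer to the aryl anion faster than the acyl group shifts, leaving an aryl ester. The aryl anion may expel the neighbouring tosylate, or oxygen may add at C4a. The fallback splits the keto acid into two plain acids and sets out from 13, 18 and 16. Hydrolysis of 18 with LiOH gives 2‑(prenyloxy)acetic acid F1. The same fluoride‑induced C–O insertion of the aryne from 13 into F1 (CsF, THF, sealed tube, heating as usual for simple acids) gives 1‑[2‑hydroxy‑3‑methoxy‑6‑(tosyloxy)‑4‑(triflyloxy)phenyl]‑2‑(prenyloxy)ethan‑1‑one F2. Oxidation of 16 (NaClO2, NaH2PO4, 2‑methyl‑2‑butene) gives 4‑(prenyloxy)benzoic acid F3. Esterification of the phenol of F2 with F3 (EDC·HCl, DMAP) gives 2‑methoxy‑6‑[2‑(prenyloxy)acetyl]‑5‑(tosyloxy)‑3‑(triflyloxy)phenyl 4‑(prenyloxy)benzoate F4. Baker–Venkataraman rearrangement of F4 (LiN(SiMe3)2, THF, −78 → 0 °C) comes back to the route at 25.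

Step 13. Hydroxide may cleave the C2–C3 bond by retro‑Claisen attack at the aryl ketone, hydrolysis of the enolised ester may stall, or the salt may lose CO2 on drying. The fallback replaces saponification by fluoride cleavage and sets out from 18. Transesterification with 2‑(trimethylsilyl)ethanol (Ti(OiPr)4 cat., toluene, heat) gives 2‑(trimethylsilyl)ethyl 2‑(prenyloxy)acetate F5. Aldol addition to 16 as in step 11 gives 2‑(trimethylsilyl)ethyl 3‑hydroxy‑2‑(prenyloxy)‑3‑[4‑(prenyloxy)phenyl]propanoate F6. Dess–Martin oxidation gives 2‑(trimethylsilyl)ethyl 3‑oxo‑2‑(prenyloxy)‑3‑[4‑(prenyloxy)phenyl]propanoate F7. CsF with 18‑crown‑6 in THF then cleaves the ester by β‑elimination and returns to the route at 22, formed in the flask of step 14.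

Step 6. Aryllithium 9 may deprotonate the neighbouring benzylic OCH2 (leading to Wittig rearrangement) instead of accepting silicon, or the hindered lithium phenoxide 10 may be sulfonylated too slowly. The fallback uses directed ortho‑metalation and sets out from 6. Carbamoylation (ClC(O)NEt2, NaH, THF) gives 3,5‑bis(benzyloxy)‑4‑methoxyphenyl N,N‑diethylcarbamate F8. Lithiation at one of the two equivalent ortho positions (s‑BuLi, TMEDA, THF, −78 °C) and quenching with Me3SiCl gives 3,5‑bis(benzyloxy)‑4‑methoxy‑2‑(trimethylsilyl)phenyl N,N‑diethylcarbamate F9. Reductive carbamate cleavage with Cp2Zr(H)Cl gives 3,5‑bis(benzyloxy)‑4‑methoxy‑2‑(trimethylsilyl)phenol F10. Tosylation (TsCl, Et3N, DMAP, CH2Cl2) comes back to the route at 11.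

**Further compounds**

F1 | step 14 | 2‑(prenyloxy)acetic acid | OC(=O)COCC=C(C)C
F2 | step 14 | 1‑[2‑hydroxy‑3‑methoxy‑6‑(tosyloxy)‑4‑(triflyloxy)phenyl]‑2‑(prenyloxy)ethan‑1‑one | COc1c(O)c(C(=O)COCC=C(C)C)c(OS(=O)(=O)c2ccc(C)cc2)cc1OS(=O)(=O)C(F)(F)F
F3 | step 14 | 4‑(prenyloxy)benzoic acid | OC(=O)c1ccc(OCC=C(C)C)cc1
F4 | step 14 | 2‑methoxy‑6‑[2‑(prenyloxy)acetyl]‑5‑(tosyloxy)‑3‑(triflyloxy)phenyl 4‑(prenyloxy)benzoate | COc1c(OC(=O)c2ccc(OCC=C(C)C)cc2)c(C(=O)COCC=C(C)C)c(OS(=O)(=O)c2ccc(C)cc2)cc1OS(=O)(=O)C(F)(F)F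
F5 | step 13 | 2‑(trimethylsilyl)ethyl 2‑(prenyloxy)acetate | C[Si](C)(C)CCOC(=O)COCC=C(C)C
F6 | step 13 | 2‑(trimethylsilyl)ethyl 3‑hydroxy‑2‑(prenyloxy)‑3‑[4‑(prenyloxy)phenyl]propanoate (racemic, both diastereomers) | C[Si](C)(C)CCOC(=O)C(OCC=C(C)C)C(O)c1ccc(OCC=C(C)C)cc1
F7 | step 13 | 2‑(trimethylsilyl)ethyl 3‑oxo‑2‑(prenyloxy)‑3‑[4‑(prenyloxy)phenyl]propanoate (racemic) | C[Si](C)(C)CCOC(=O)C(OCC=C(C)C)C(=O)c1ccc(OCC=C(C)C)cc1
F8 | step 6 | 3,5‑bis(benzyloxy)‑4‑methoxyphenyl N,N‑diethylcarbamate | CCN(CC)C(=O)Oc1cc(OCc2ccccc2)c(OC)c(OCc2ccccc2)c1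
F9 | step 6 | 3,5‑bis(benzyloxy)‑4‑methoxy‑2‑(trimethylsilyl)phenyl N,N‑diethylcarbamate | CCN(CC)C(=O)Oc1cc(OCc2ccccc2)c(OC)c(OCc2ccccc2)c1[Si](C)(C)C
F10 | step 6 | 3,5‑bis(benzyloxy)‑4‑methoxy‑2‑(trimethylsilyl)phenol | Oc1cc(OCc2ccccc2)c(OC)c(OCc2ccccc2)c1[Si](C)(C)C
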